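**Retrosynthetic overview**
1. Target 18 comes from its 5-O-methyl ether 17 by cleaving one chelated methyl ether (last step).
2. The second pyranone (genistein half) comes from deoxybenzoin 16 plus one carbon from DMF. 16 comes from Friedel–Crafts acylation of the C2-symmetric 2-aryloxy-5-methoxyresorcinol 14 with 4-hydroxyphenylacetic acid; symmetry plus the OMe block fix the 8-aryloxy pattern.
3. The first pyranone (8-chloro-isoflavone half, in 14) comes from oxidative 1,2-aryl shift and cyclisation of the 2'-hydroxychalcone 12.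
4. Chalcone 12 comes from a Claisen–Schmidt aldol condensation of acetophenone 10 (from 2-chlororesorcinol) with the diaryl-ether aldehyde 7; this C–C bond joins the two halves.
5. Aldehyde 7 comes from SNAr of phenol 5 on 4-fluorobenzaldehyde; 5 comes from 5-methoxyresorcinol (MOM protection, directed lithiation, oxidation).

Assumption: the target SMILES has no stereocentre and no stereogenic double bond, so it is achiral and no asymmetric step is needed; the stereocentres in 11 and 13 are racemic and are destroyed later.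

**Step 1**
Reactants: 1 5-methoxyresorcinol (5-methoxybenzene-1,3-diol)
Product: 2 1-methoxy-3,5-bis(methoxymethoxy)benzene
Conditions: NaH (2.4 equiv), MOMCl (2.4 equiv), DMF, 0 °C → rt
Reagents that add atoms: chloromethyl methyl ether (MOMCl), COCCl
Why: Williamson O-alkylation of both phenoxides gives the base-stable bis-MOM ether, whose OMOM groups are strong ortho-directing groups for step 2.

**Step 2**
Reactants: 2 1-methoxy-3,5-bis(methoxymethoxy)benzene
Product: 5 4-methoxy-2,6-bis(methoxymethoxy)phenol, via aryllithium 3 (not isolated), via dimethyl arylboronate 4 (not isolated)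
Conditions: n-BuLi, THF, 0 °C → rt; B(OMe)3, −78 °C → rt; 30% H2O2, aq NaOH, 0 °C
Reagents that add atoms: n-butyllithium, [Li]CCCC (Li of 3); trimethyl borate, COB(OC)OC (B(OMe)2 of 4); hydrogen peroxide, OO (phenol O of 5)
Why: Directed ortho-metalation is expected at the CH flanked by the two chelating OMOM groups (stronger directors than OMe), and borylation followed by oxidative C–B to C–O migration gives the C2-symmetric phenol (two equivalent aryl H in the NMR confirm the regiochemistry).

**Step 3**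
Reactants: 5 4-methoxy-2,6-bis(methoxymethoxy)phenol; 6 4-fluorobenzaldehyde
Product: 7 4-[4-methoxy-2,6-bis(methoxymethoxy)phenoxy]benzaldehyde
Conditions: K2CO3, DMF, 120 °C, N2
Reagents that add atoms: none
Why: Nucleophilic aromatic substitution (SNAr) of the para-formyl-activated fluoride by the electron-rich phenoxide forms the diaryl ether; MOM ethers and the aldehyde tolerate carbonate base.

**Step 4**
Reactants: 8 2-chlororesorcinol (2-chlorobenzene-1,3-diol)
Product: 9 1-(3-chloro-2,4-dihydroxyphenyl)ethan-1-one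
Conditions: AcOH, BF3·Et2O, 90 °C; aq NaOAc
Reagents that add atoms: acetic acid, CC(=O)O
Why: Friedel–Crafts (Nencki-type) C-acetylation occurs at C4, which is equivalent to C6 and ortho/para to the two hydroxyls, so only one regioisomer can form.

**Step 5**
Reactants: 9 1-(3-chloro-2,4-dihydroxyphenyl)ethan-1-one
Product: 10 1-[3-chloro-2-hydroxy-4-(methoxymethoxy)phenyl]ethan-1-one
Conditions: MOMCl (1.1 equiv), K2CO3, acetone, 0 °C → rt
Reagents that add atoms: chloromethyl methyl ether (MOMCl), COCCl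
Why: Selective Williamson O-alkylation of the 4-OH works because the 2-OH is tied up in a hydrogen bond to the ketone and is much less nucleophilic.

**Step 6**
Reactants: 7 4-[4-methoxy-2,6-bis(methoxymethoxy)phenoxy]benzaldehyde; 10 1-[3-chloro-2-hydroxy-4-(methoxymethoxy)phenyl]ethan-1-one
Product: 12 (E)-1-[3-chloro-2-hydroxy-4-(methoxymethoxy)phenyl]-3-{4-[4-methoxy-2,6-bis(methoxymethoxy)phenoxy]phenyl}prop-2-en-1-one, via β-hydroxy ketone 11 (not isolated)
Conditions: KOH (50% aq), EtOH, rt, 36 h; AcOH to pH 6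
Reagents that add atoms: none
Why: Intermolecular Claisen–Schmidt aldol addition of the methyl ketone enolate to the non-enolisable aldehyde, then E1cB dehydration, gives the thermodynamically favoured E-chalcone; MOM ethers, aryl chloride and diaryl ether are inert to hydroxide.

**Step 7**
Reactants: 12 the (E)-2'-hydroxychalcone
Product: 13 rac-1-[3-chloro-2-hydroxy-4-(methoxymethoxy)phenyl]-3,3-dimethoxy-2-{4-[4-methoxy-2,6-bis(methoxymethoxy)phenoxy]phenyl}propan-1-one
Conditions: Tl(NO3)3·3H2O (1.2 equiv), MeOH/HC(OMe)3 (1:1), 0 °C → rt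
Reagents that add atoms: methanol, CO
Why: Oxythallation of the enone triggers a 1,2-shift of the electron-rich 4-aryloxyphenyl group from C-β to C-α (McKillop–Taylor oxidative rearrangement) and the oxocarbenium ion is trapped as the dimethyl acetal; the new stereocentre is racemic and is lost in step 8.

**Step 8**
Reactants: 13 the rearranged dimethyl acetal
Product: 14 8-chloro-3-[4-(2,6-dihydroxy-4-methoxyphenoxy)phenyl]-7-hydroxy-4H-chromen-4-one
Conditions: 10% HCl in MeOH, 60 °C
Reagents that add atoms: none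
Why: Acid removes the three MOM acetals and drives attack of the 2'-OH on the acetal carbon with loss of two MeOH (cyclodehydration), giving the aromatic 4H-chromen-4-one ring while the aryl methyl ether survives.

**Step 9**
Reactants: 14 8-chloro-3-[4-(2,6-dihydroxy-4-methoxyphenoxy)phenyl]-7-hydroxy-4H-chromen-4-one; 15 4-hydroxyphenylacetic acid
Product: 16 8-chloro-3-(4-{2,6-dihydroxy-3-[2-(4-hydroxyphenyl)acetyl]-4-methoxyphenoxy}phenyl)-7-hydroxy-4H-chromen-4-one
Conditions: BF3·Et2O (solvent/promoter), 85 °C, N2; aq NaOAc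
Reagents that add atoms: none
Why: Friedel–Crafts C-acylation can only occur at the two equivalent CH positions of the C2-symmetric phloroglucinol-type ring (ortho to OH and OMe, para to OH), since the chromone ring and the central ring are far less nucleophilic.

**Step 10**
Reactants: 16 the deoxybenzoin
Product: 17 8-[4-(8-chloro-7-hydroxy-4-oxo-4H-chromen-3-yl)phenoxy]-7-hydroxy-3-(4-hydroxyphenyl)-5-methoxy-4H-chromen-4-one
Conditions: BF3·Et2O, DMF, MsCl, 50 → 80 °C; H2O
Reagents that add atoms: N,N-dimethylformamide, CN(C)C=O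
Why: Vilsmeier-type C-formylation of the activated methylene and ring closure through the only ortho-hydroxyl (the other ortho position is OMe) forms the second isoflavone with the aryloxy group necessarily at C-8.

**Step 11**
Reactants: 17 the 5-O-methyl ether
Product: 18 bisoflavolin H, 8-[4-(8-chloro-7-hydroxy-4-oxo-4H-chromen-3-yl)phenoxy]-5,7-dihydroxy-3-(4-hydroxyphenyl)-4H-chromen-4-one
Conditions: BBr3 (8 equiv), CH2Cl2, −78 °C → rt; MeOH, H2O
Reagents that add atoms: none
Why: Lewis-acid O-demethylation of the peri 5-OMe is fast because of chelation to the C-4 carbonyl, and the diaryl ether, aryl chloride and chromone rings are inert to BBr3 at room temperature.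

**Compound list**
1 | 5-methoxyresorcinol (5-methoxybenzene-1,3-diol) | COc1cc(O)cc(O)c1 | starting material
2 | 1-methoxy-3,5-bis(methoxymethoxy)benzene | COCOc1cc(OC)cc(OCOC)c1 | intermediate
3 | [4-methoxy-2,6-bis(methoxymethoxy)phenyl]lithium (not isolated) | [Li]c1c(OCOC)cc(OC)cc1OCOC | intermediate
4 | dimethyl [4-methoxy-2,6-bis(methoxymethoxy)phenyl]boronate (not isolated) | COB(OC)c1c(OCOC)cc(OC)cc1OCOC | intermediate
5 | 4-methoxy-2,6-bis(methoxymethoxy)phenol | Oc1c(OCOC)cc(OC)cc1OCOC | intermediate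
6 | 4-fluorobenzaldehyde | O=Cc1ccc(F)cc1 | starting material
7 | 4-[4-methoxy-2,6-bis(methoxymethoxy)phenoxy]benzaldehyde | O=Cc1ccc(Oc2c(OCOC)cc(OC)cc2OCOC)cc1 | intermediate
8 | 2-chlororesorcinol (2-chlorobenzene-1,3-diol) | Oc1cccc(O)c1Cl | starting material
9 | 1-(3-chloro-2,4-dihydroxyphenyl)ethan-1-one | CC(=O)c1ccc(O)c(Cl)c1O | intermediate
10 | 1-[3-chloro-2-hydroxy-4-(methoxymethoxy)phenyl]ethan-1-one | CC(=O)c1ccc(OCOC)c(Cl)c1O | intermediate
11 | rac-1-[3-chloro-2-hydroxy-4-(methoxymethoxy)phenyl]-3-hydroxy-3-{4-[4-methoxy-2,6-bis(methoxymethoxy)phenoxy]phenyl}propan-1-one (aldol adduct, not isolated) | COCOc1ccc(C(=O)CC(O)c2ccc(Oc3c(OCOC)cc(OC)cc3OCOC)cc2)c(O)c1Cl | intermediate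
12 | (E)-1-[3-chloro-2-hydroxy-4-(methoxymethoxy)phenyl]-3-{4-[4-methoxy-2,6-bis(methoxymethoxy)phenoxy]phenyl}prop-2-en-1-one | COCOc1ccc(C(=O)/C=C/c2ccc(Oc3c(OCOC)cc(OC)cc3OCOC)cc2)c(O)c1Cl | intermediate
13 | rac-1-[3-chloro-2-hydroxy-4-(methoxymethoxy)phenyl]-3,3-dimethoxy-2-{4-[4-methoxy-2,6-bis(methoxymethoxy)phenoxy]phenyl}propan-1-one | COCOc1ccc(C(=O)C(C(OC)OC)c2ccc(Oc3c(OCOC)cc(OC)cc3OCOC)cc2)c(O)c1Cl | intermediate
14 | 8-chloro-3-[4-(2,6-dihydroxy-4-methoxyphenoxy)phenyl]-7-hydroxy-4H-chromen-4-one | O=c1c(-c2ccc(Oc3c(O)cc(OC)cc3O)cc2)coc2c(Cl)c(O)ccc12 | intermediate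
15 | 4-hydroxyphenylacetic acid | OC(=O)Cc1ccc(O)cc1 | starting material
16 | 8-chloro-3-(4-{2,6-dihydroxy-3-[2-(4-hydroxyphenyl)acetyl]-4-methoxyphenoxy}phenyl)-7-hydroxy-4H-chromen-4-one | O=c1c(-c2ccc(Oc3c(O)cc(OC)c(C(=O)Cc4ccc(O)cc4)c3O)cc2)coc2c(Cl)c(O)ccc12 | intermediate
17 | 8-[4-(8-chloro-7-hydroxy-4-oxo-4H-chromen-3-yl)phenoxy]-7-hydroxy-3-(4-hydroxyphenyl)-5-methoxy-4H-chromen-4-one | O=c1c(-c2ccc(Oc3c(O)cc(OC)c4c(=O)c(-c5ccc(O)cc5)coc34)cc2)coc2c(Cl)c(O)ccc12 | intermediate
18 | bisoflavolin H, 8-[4-(8-chloro-7-hydroxy-4-oxo-4H-chromen-3-yl)phenoxy]-5,7-dihydroxy-3-(4-hydroxyphenyl)-4H-chromen-4-one | O=c1c(-c2ccc(Oc3c(O)cc(O)c4c(=O)c(-c5ccc(O)cc5)coc34)cc2)coc2c(Cl)c(O)ccc12 | target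

**Totals**
Total step count: 11. Longest linear sequence: 9 steps (steps 1, 2, 3, 6, 7, 8, 9, 10, 11). Steps 4 and 5 form the two-step side branch to 10.

**Three steps most likely to fail, with fallbacks**

Step 7 (thallium(III) oxidative rearrangement): the very electron-rich tetra-oxygenated ring could be oxidised, or the free 2'-OH could divert the reaction towards an aurone. The fallback sets out from chalcone 12 and comes back at isoflavone 14 without any oxidant stronger than alkaline peroxide. The 2'-OH of 12 is capped (NaH, MOMCl, DMF) to give (E)-1-[3-chloro-2,4-bis(methoxymethoxy)phenyl]-3-{4-[4-methoxy-2,6-bis(methoxymethoxy)phenoxy]phenyl}prop-2-en-1-one F1. Weitz–Scheffer epoxidation (H2O2, NaOH, MeOH/THF) gives the racemic trans-chalcone epoxide [3-chloro-2,4-bis(methoxymethoxy)phenyl](3-{4-[4-methoxy-2,6-bis(methoxymethoxy)phenoxy]phenyl}oxiran-2-yl)methanone F2. BF3·Et2O in CH2Cl2 at −20 °C opens the epoxide at the benzylic carbon and a 1,2-aroyl shift delivers the β-keto aldehyde 3-[3-chloro-2,4-bis(methoxymethoxy)phenyl]-2-{4-[4-methoxy-2,6-bis(methoxymethoxy)phenoxy]phenyl}-3-oxopropanal F3. The HCl/MeOH treatment of step 8 then removes all four MOM groups and cyclises F3 to 14.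

Step 9 (BF3-mediated acylation of the complex polyphenol 14): low solubility, O-acylation or decomposition at 85 °C could limit conversion. The fallback sets out from 14 and comes back at 16 by a Houben–Hoesch reaction. 14 and 4-hydroxyphenylacetonitrile are treated with ZnCl2 and dry HCl gas in dioxane/Et2O at 0 °C. The nitrilium electrophile attacks the same symmetric ring position and precipitates the ketiminium chloride of 16, 1-amino-1-{3-[4-(8-chloro-7-hydroxy-4-oxo-4H-chromen-3-yl)phenoxy]-2,4-dihydroxy-6-methoxyphenyl}-2-(4-hydroxyphenyl)ethan-1-iminium chloride F4. Heating F4 in water hydrolyses it to deoxybenzoin 16.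

Step 2 (lithiation/borylation/oxidation): the hindered, electron-rich boronate may protodeboronate before oxidation, and some lithiation next to OMe would give an inseparable oily phenol mixture. The fallback sets out from 2 and comes back at 5, forming the C–O bond by Baeyer–Villiger chemistry instead. Aryllithium 3 is generated as before but quenched with DMF to give crystalline 4-methoxy-2,6-bis(methoxymethoxy)benzaldehyde F5, from which any unsymmetrical isomer is removed by recrystallisation. Dakin-type Baeyer–Villiger oxidation (mCPBA, NaHCO3, CH2Cl2) gives 4-methoxy-2,6-bis(methoxymethoxy)phenyl formate F6, and methanolysis (K2CO3, MeOH, rt) releases phenol 5.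

**Further compounds**
F1 | step 7 | (E)-1-[3-chloro-2,4-bis(methoxymethoxy)phenyl]-3-{4-[4-methoxy-2,6-bis(methoxymethoxy)phenoxy]phenyl}prop-2-en-1-one | COCOc1ccc(C(=O)/C=C/c2ccc(Oc3c(OCOC)cc(OC)cc3OCOC)cc2)c(OCOC)c1Cl
F2 | step 7 | rac-trans-[3-chloro-2,4-bis(methoxymethoxy)phenyl](3-{4-[4-methoxy-2,6-bis(methoxymethoxy)phenoxy]phenyl}oxiran-2-yl)methanone (one enantiomer drawn) | COCOc1ccc(C(=O)[C@H]4O[C@@H]4c2ccc(Oc3c(OCOC)cc(OC)cc3OCOC)cc2)c(OCOC)c1Cl
F3 | step 7 | rac-3-[3-chloro-2,4-bis(methoxymethoxy)phenyl]-2-{4-[4-methoxy-2,6-bis(methoxymethoxy)phenoxy]phenyl}-3-oxopropanal | COCOc1ccc(C(=O)C(C=O)c2ccc(Oc3c(OCOC)cc(OC)cc3OCOC)cc2)c(OCOC)c1Cl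
F4 | step 9 | 1-amino-1-{3-[4-(8-chloro-7-hydroxy-4-oxo-4H-chromen-3-yl)phenoxy]-2,4-dihydroxy-6-methoxyphenyl}-2-(4-hydroxyphenyl)ethan-1-iminium chloride (ketiminium chloride of 16) | O=c1c(-c2ccc(Oc3c(O)cc(OC)c(C(=[NH2+])Cc4ccc(O)cc4)c3O)cc2)coc2c(Cl)c(O)ccc12.[Cl-]
F5 | step 2 | 4-methoxy-2,6-bis(methoxymethoxy)benzaldehyde | O=Cc1c(OCOC)cc(OC)cc1OCOC
F6 | step 2 | 4-methoxy-2,6-bis(methoxymethoxy)phenyl formate | O=COc1c(OCOC)cc(OC)cc1OCOC
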